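**Retrosynthetic overview**

- Feature: in the 1,2-dioxane ring, C3–C4–C5–C6 is a four-carbon chain whose end carbons carry the peroxide oxygens O2 and O1. Tying C3 to C6 gives a cyclobutanol, so the dioxane is cut back to cyclobutanol 16 plus dioxygen (C3–C6 broken, C6–O1 and O2–C3 formed); C3–OH to C3–H reduction and desilylation follow.
- Cyclobutanol 16 comes from methyl propanoate enolate and the 2,2-disubstituted cyclobutanone 14, which comes from methyl ketone 11 and a cyclopropyl sulfonium ylide.
- Ketone 11 comes from olefination and conjugate reduction of the α-silyloxy aldehyde 7, made by eliminative opening of the asymmetric epoxide of β-cyclogeraniol (from β-cyclocitral). This epoxidation sets the only controlled stereocentre, the cyclohexane carbinol carbon.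
- Ring order: cyclohexane (purchased), transient oxirane, oxaspiropentane, cyclobutane, 1,2-dioxane. C6, C3 and propanoate C2 arise without control, and the (2S,3S,6R) isomer is separated after the reduction.

Key step: step 11

Remark: the face selectivity of the tartrate-controlled epoxidation is assumed to follow the usual empirical rule for this tetrasubstituted allylic alcohol, and the three dioxane-side stereocentres are accepted as uncontrolled.

**Route**

Step 1
Reactants: 1 β-cyclocitral (2,6,6-trimethylcyclohex-1-ene-1-carbaldehyde)
Product: 2 β-cyclogeraniol ((2,6,6-trimethylcyclohex-1-en-1-yl)methanol)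
Conditions: NaBH4, CeCl3·7H2O, MeOH, 0 °C
Reagents that add atoms: none
Why: Luche reduction, in which the cerium-activated borohydride adds hydride 1,2 to the hindered, fully substituted enal and gives the primary allylic alcohol needed for the epoxidation without conjugate reduction.

Step 2
Reactants: 2 β-cyclogeraniol
Product: 3 [(1R,6R)-2,2,6-trimethyl-7-oxabicyclo[4.1.0]heptan-1-yl]methanol
Conditions: Ti(OiPr)4 (cat.), D-(−)-diethyl tartrate (diethyl (2S,3S)-tartrate, cat.), t-BuOOH, 4 Å molecular sieves, CH2Cl2, −20 °C
Reagents that add atoms: tert-butyl hydroperoxide, CC(C)(C)OO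
Why: Sharpless asymmetric epoxidation, in which the allylic alkoxide binds the complex formed from Ti(OiPr)4 and the tartrate and the peroxide oxygen is delivered to one alkene face, which with the unnatural D-(−)-tartrate should be the face that gives the (1R,6R) epoxide, so the C1–O bond of the future carbinol is set here and is not broken again.

Step 3
Reactants: 3 epoxy alcohol
Product: 4 triethyl{[(1R,6R)-2,2,6-trimethyl-7-oxabicyclo[4.1.0]heptan-1-yl]methoxy}silane
Conditions: Et3SiCl, imidazole, CH2Cl2, 0 °C
Reagents that add atoms: chlorotriethylsilane, CC[Si](Cl)(CC)CC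
Why: Standard silylation of the primary hydroxyl, which removes the acidic proton (and any alkoxide-driven epoxide migration) before the amide-base step and installs a group that can later be oxidised off directly.

Step 4
Reactants: 4 epoxy silyl ether
Product: 5 (1S)-2,2-dimethyl-6-methylidene-1-[(triethylsilyloxy)methyl]cyclohexan-1-ol
Conditions: Et2AlCl, lithium 2,2,6,6-tetramethylpiperidide (from the amine and n-BuLi), toluene, 0 °C to rt; aq. potassium sodium tartrate work-up
Reagents that add atoms: none
Why: Base-promoted isomerisation of an epoxide to an allylic alcohol, in which the aluminium of Et2Al(TMP) binds the epoxide oxygen and the hindered amide removes a syn proton from the most accessible β-carbon, the C6 methyl group, through a cyclic transition state, so the C6–O bond breaks to the exocyclic methylene while the C1–O bond keeps its configuration (C1 becomes the (1S) carbinol and C6 is no longer a stereocentre).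

Step 5
Reactants: 5 tertiary allylic alcohol
Product: 6 triethyl({(1S)-2,2-dimethyl-6-methylidene-1-[(triethylsilyloxy)methyl]cyclohexyl}oxy)silane
Conditions: Et3SiOTf, 2,6-lutidine, CH2Cl2, −78 to 0 °C
Reagents that add atoms: triethylsilyl trifluoromethanesulfonate, CC[Si](CC)(CC)OS(=O)(=O)C(F)(F)F
Why: Silyl triflate with a hindered pyridine base is the standard way to silylate a crowded tertiary alcohol, and the ether blocks α-ketol rearrangement at the aldehyde stage and alkoxide chemistry in the later base steps.

Step 6
Reactants: 6 bis-silyl ether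
Product: 7 (1S)-2,2-dimethyl-6-methylidene-1-(triethylsilyloxy)cyclohexane-1-carbaldehyde
Conditions: (COCl)2, DMSO, CH2Cl2, −78 to −30 °C; then Et3N, −78 °C to rt
Reagents that add atoms: none
Why: Swern oxidation carried out directly on a primary triethylsilyl ether, in which the chlorosulfonium salt exchanges the primary O–Si bond for an alkoxysulfonium ion that collapses to the aldehyde on adding amine, whereas the far more hindered tertiary silyl ether does not exchange, so no free α-hydroxy aldehyde is ever present.

Step 7
Reactants: 7 α-silyloxy aldehyde; 8 dimethyl (2-oxopropyl)phosphonate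
Product: 9 (3E)-4-[(1S)-2,2-dimethyl-6-methylidene-1-(triethylsilyloxy)cyclohexyl]but-3-en-2-one
Conditions: NaH, THF, 0 °C to 50 °C
Reagents that add atoms: dimethyl (2-oxopropyl)phosphonate, CC(=O)CP(=O)(OC)OC
Why: Horner–Wadsworth–Emmons olefination, in which the aldehyde has no α-hydrogen and cannot enolise, so the stabilised phosphonate anion should add even to this neopentyl-type carbonyl and give the (E)-enone, whose geometry is removed in the next step.

Step 8
Reactants: 9 enone
Product: 11 4-[(1S)-2,2-dimethyl-6-methylidene-1-(triethylsilyloxy)cyclohexyl]butan-2-one, via silyl enol ether 10 (not isolated)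
Conditions: [(Ph3P)CuH]6 (cat.), PhMe2SiH, toluene, rt; then K2CO3 (cat.), MeOH, 0 °C
Reagents that add atoms: none
Why: Copper hydride conjugate reduction (1,4-hydrosilylation), in which the phosphine-ligated copper hydride adds only to the electron-poor enone, the silane turns the copper enolate over to silyl enol ether 10 and mild methanolysis releases the ketone, so the unactivated exocyclic methylene, the carbonyl and the silyl ether are left alone.

Step 9
Reactants: 11 methyl ketone; 12 cyclopropyldiphenylsulfonium tetrafluoroborate
Product: 14 2-{2-[(1S)-2,2-dimethyl-6-methylidene-1-(triethylsilyloxy)cyclohexyl]ethyl}-2-methylcyclobutan-1-one, via oxaspiropentane 13 (not isolated)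
Conditions: KOH, DMSO, rt; then LiBF4 (cat.), toluene, rt
Reagents that add atoms: cyclopropyldiphenylsulfonium tetrafluoroborate, F[B-](F)(F)F.C1CC1[S+](c1ccccc1)c1ccccc1
Why: Sulfonium ylide spiroannulation, in which the reversibly formed cyclopropylide adds to the unhindered methyl ketone and closes to oxaspiropentane 13, whose epoxide opens at the fully substituted carbon under lithium ion catalysis to a cyclopropylcarbinyl cation that ring-expands (semipinacol-type 1,2-shift) to the cyclobutanone with the quaternary carbon next to the carbonyl; this new centre forms without control, which does not matter because it becomes a planar radical in step 11.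

Step 10
Reactants: 14 cyclobutanone; 15 methyl propanoate
Product: 16 methyl 2-(1-hydroxy-2-methyl-2-{2-[(1S)-2,2-dimethyl-6-methylidene-1-(triethylsilyloxy)cyclohexyl]ethyl}cyclobutyl)propanoate (diastereomer mixture)
Conditions: LiN(iPr)2, THF, −78 °C, methyl propanoate; then 14, −78 °C; AcOH quench at −78 °C
Reagents that add atoms: methyl propanoate, CCC(=O)OC
Why: Aldol addition of an ester lithium enolate to a ketone, in which the strained cyclobutanone carbonyl is highly electrophilic, addition and acidic quench at −78 °C forestall retro-aldol cleavage, and the new carbinol and propanoate centres are taken as a mixture because the first is destroyed and the second is labile in step 11.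

Step 11
Reactants: 16 tertiary cyclobutanol; 17 dioxygen
Product: 19 methyl 2-[3-hydroxy-6-methyl-6-{2-[(1S)-2,2-dimethyl-6-methylidene-1-(triethylsilyloxy)cyclohexyl]ethyl}-1,2-dioxan-3-yl]propanoate (1,2-dioxan-3-ol; wanted C6 epimer formed together with its C6 epimer), via hydroperoxy keto ester 18 (not isolated)
Conditions: Co(acac)2 (10 mol %), O2 (1 atm), CH2Cl2, rt
Reagents that add atoms: dioxygen, O=O
Why: The cyclobutanol exchanges onto cobalt, which dioxygen raises to the trivalent state, and the trivalent cobalt alkoxide releases an alkoxy radical whose β-scission, driven by loss of ring strain, breaks the C3–C6 bond toward the fully substituted ring carbon and leaves the C3 ketone and a tertiary C6 radical. That radical captures dioxygen, the peroxyl radical is brought to the hydroperoxide level (18) by divalent cobalt, and the peroxide oxygen adds to the C3 ketone, so C6–O1 and O2–C3 form in one operation. The closest known reaction type is the cobalt-catalysed aerobic ring expansion of cyclobutanols to 1,2-dioxan-3-ols, applied here to a tertiary cyclobutanol that carries an ester side chain. The 1,2-dioxane closes by 6-exo-trig attack of the hydroperoxide (or its cobalt peroxide) on the carbonyl carbon. C6 comes from a planar radical remote from the carbinol centre and forms as both epimers, C3 is an equilibrating hemiketal carbon and propanoate C2 epimerises through the open β-keto ester, so no stereocentre is controlled here and the isomers are carried on together. The step needs scission of the ring bond to C6 rather than of the bond to the ring CH2 or of the exocyclic bond to the propanoate carbon, which strain release and the stability of the tertiary radical secure, and it needs oxygen capture to outpace 5-exo or 6-endo addition of the C6 radical to the exocyclic methylene, which fast trapping under an oxygen atmosphere and the absence of any silane secure.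

Step 12
Reactants: 19 1,2-dioxan-3-ol (isomer mixture)
Product: 20 methyl (2S)-2-[(3S,6R)-6-methyl-6-{2-[(1S)-2,2-dimethyl-6-methylidene-1-(triethylsilyloxy)cyclohexyl]ethyl}-1,2-dioxan-3-yl]propanoate
Conditions: Et3SiH (excess), Me3SiOTf (0.2 equiv), CH2Cl2, −78 °C; Et3N quench; preparative HPLC
Reagents that add atoms: none
Why: Ionic reduction through a peroxycarbenium ion, in which the silyl triflate ionises the C3–OH bond with assistance from the lone pair of O2 and triethylsilane transfers hydride to C3, which fixes C3 and the until then labile propanoate C2; no useful bias is expected at either centre (nor was any available at C6), so the (2S,3S,6R) isomer, with the C3 side chain cis to the C6 ethylene tether, is isolated from the other diastereomers by preparative HPLC.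

Step 13
Reactants: 20 silyl-protected dioxane ester
Product: 21 methyl (2S)-2-[(3S,6R)-6-{2-[(1S)-1-hydroxy-2,2-dimethyl-6-methylidenecyclohexyl]ethyl}-6-methyl-1,2-dioxan-3-yl]propanoate (target)
Conditions: HF·pyridine, pyridine, THF, 0 °C to rt
Reagents that add atoms: none
Why: Fluoride-assisted cleavage of the Si–O bond under buffered, non-basic conditions, chosen because base could trigger Kornblum–DeLaMare cleavage at C3–H or β-elimination at propanoate C2, leaves the peroxide, the ester and all four stereocentres untouched.

**Compound list**

1 | β-cyclocitral (2,6,6-trimethylcyclohex-1-ene-1-carbaldehyde) | CC1=C(C=O)C(C)(C)CCC1 | starting material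
2 | β-cyclogeraniol ((2,6,6-trimethylcyclohex-1-en-1-yl)methanol) | CC1=C(CO)C(C)(C)CCC1 | intermediate
3 | [(1R,6R)-2,2,6-trimethyl-7-oxabicyclo[4.1.0]heptan-1-yl]methanol | C[C@@]12CCCC(C)(C)[C@@]1(O2)CO | intermediate
4 | triethyl{[(1R,6R)-2,2,6-trimethyl-7-oxabicyclo[4.1.0]heptan-1-yl]methoxy}silane | C[C@@]12CCCC(C)(C)[C@@]1(O2)CO[Si](CC)(CC)CC | intermediate
5 | (1S)-2,2-dimethyl-6-methylidene-1-[(triethylsilyloxy)methyl]cyclohexan-1-ol | C=C1CCCC(C)(C)[C@@]1(O)CO[Si](CC)(CC)CC | intermediate
6 | triethyl({(1S)-2,2-dimethyl-6-methylidene-1-[(triethylsilyloxy)methyl]cyclohexyl}oxy)silane | C=C1CCCC(C)(C)[C@@]1(O[Si](CC)(CC)CC)CO[Si](CC)(CC)CC | intermediate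
7 | (1S)-2,2-dimethyl-6-methylidene-1-(triethylsilyloxy)cyclohexane-1-carbaldehyde | C=C1CCCC(C)(C)[C@@]1(O[Si](CC)(CC)CC)C=O | intermediate
8 | dimethyl (2-oxopropyl)phosphonate | CC(=O)CP(=O)(OC)OC | starting material
9 | (3E)-4-[(1S)-2,2-dimethyl-6-methylidene-1-(triethylsilyloxy)cyclohexyl]but-3-en-2-one | C=C1CCCC(C)(C)[C@@]1(O[Si](CC)(CC)CC)/C=C/C(C)=O | intermediate
10 | dimethylphenylsilyl enol ether of 11 (enol ether geometry not defined) | C=C1CCCC(C)(C)[C@@]1(O[Si](CC)(CC)CC)CC=C(C)O[Si](C)(C)c1ccccc1 | intermediate (not isolated)
11 | 4-[(1S)-2,2-dimethyl-6-methylidene-1-(triethylsilyloxy)cyclohexyl]butan-2-one | C=C1CCCC(C)(C)[C@@]1(O[Si](CC)(CC)CC)CCC(C)=O | intermediate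
12 | cyclopropyldiphenylsulfonium tetrafluoroborate | F[B-](F)(F)F.C1CC1[S+](c1ccccc1)c1ccccc1 | starting material
13 | 2-{2-[(1S)-2,2-dimethyl-6-methylidene-1-(triethylsilyloxy)cyclohexyl]ethyl}-2-methyl-1-oxaspiro[2.2]pentane (both C2 epimers) | C=C1CCCC(C)(C)[C@@]1(O[Si](CC)(CC)CC)CCC1(C)OC12CC2 | intermediate (not isolated)
14 | 2-{2-[(1S)-2,2-dimethyl-6-methylidene-1-(triethylsilyloxy)cyclohexyl]ethyl}-2-methylcyclobutan-1-one (both C2 epimers) | C=C1CCCC(C)(C)[C@@]1(O[Si](CC)(CC)CC)CCC1(C)CCC1=O | intermediate
15 | methyl propanoate | CCC(=O)OC | starting material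
16 | methyl 2-(1-hydroxy-2-methyl-2-{2-[(1S)-2,2-dimethyl-6-methylidene-1-(triethylsilyloxy)cyclohexyl]ethyl}cyclobutyl)propanoate (diastereomer mixture at both cyclobutane centres and propanoate C2) | C=C1CCCC(C)(C)[C@@]1(O[Si](CC)(CC)CC)CCC1(C)CCC1(O)C(C)C(=O)OC | intermediate
17 | dioxygen | O=O | starting material
18 | methyl 8-[(1S)-2,2-dimethyl-6-methylidene-1-(triethylsilyloxy)cyclohexyl]-6-hydroperoxy-2,6-dimethyl-3-oxooctanoate (both C6 epimers) | C=C1CCCC(C)(C)[C@@]1(O[Si](CC)(CC)CC)CCC(C)(OO)CCC(=O)C(C)C(=O)OC | intermediate (not isolated)
19 | methyl 2-[3-hydroxy-6-methyl-6-{2-[(1S)-2,2-dimethyl-6-methylidene-1-(triethylsilyloxy)cyclohexyl]ethyl}-1,2-dioxan-3-yl]propanoate; wanted C6 epimer drawn (descriptor 6S here, the same spatial arrangement as 6R in the target), formed with its C6 epimer, C3 and propanoate C2 not fixed | C=C1CCCC(C)(C)[C@@]1(O[Si](CC)(CC)CC)CC[C@@]1(C)CCC(O)(C(C)C(=O)OC)OO1 | intermediate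
20 | methyl (2S)-2-[(3S,6R)-6-methyl-6-{2-[(1S)-2,2-dimethyl-6-methylidene-1-(triethylsilyloxy)cyclohexyl]ethyl}-1,2-dioxan-3-yl]propanoate | C=C1CCCC(C)(C)[C@@]1(O[Si](CC)(CC)CC)CC[C@@]1(C)CC[C@@H]([C@H](C)C(=O)OC)OO1 | intermediate
21 | methyl (2S)-2-[(3S,6R)-6-{2-[(1S)-1-hydroxy-2,2-dimethyl-6-methylidenecyclohexyl]ethyl}-6-methyl-1,2-dioxan-3-yl]propanoate (CNP0255906.1) | C=C1CCCC(C)(C)[C@@]1(O)CC[C@@]1(C)CC[C@@H]([C@H](C)C(=O)OC)OO1 | target

**Totals**

Total step count: 13. Longest linear sequence: 13 steps (from β-cyclocitral 1 to 21).

**Steps most likely to fail**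

1. Step 11 (ring expansion). The alkoxy radical may expel the ester-stabilised propanoate radical (the radical counterpart of a retro-aldol), or the β-hydroxy ester may chelate cobalt so that turnover stalls. The fallback keeps the same C3–C6 cleavage but moves the propanoate to a later bond formation. It sets out from cyclobutanone 14, which is reduced with NaBH4 in MeOH at 0 °C to the secondary cyclobutanol F1. The same Co(acac)2/O2 conditions should then give the 6,6-disubstituted 1,2-dioxan-3-ol F2, which already has hydrogen on C3. Acetylation (Ac2O, pyridine, DMAP) gives the 3-acetoxy-1,2-dioxane F3. A catalytic Lewis acid (Me3SiOTf or Sc(OTf)3, CH2Cl2, −78 °C) ionises F3 to the peroxycarbenium ion, which is captured by 1-methoxy-1-(trimethylsilyloxy)prop-1-ene (CC=C(OC)O[Si](C)(C)C) in a Mukaiyama-type addition that forms the C3–C2 bond. After HPLC separation this returns to the route at 20.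

2. Step 12 (ionic reduction). The silyl triflate, or triflic acid released from it, may ionise or cleave the tertiary allylic silyl ether, or the peroxide may fragment by O–O heterolysis before hydride transfer. The fallback moves the activation from the Lewis acid to the substrate. It sets out from 19, which is acetylated (Ac2O, DMAP, Et3N, CH2Cl2, 0 °C) to the peroxyketal acetate F4. The acetate should ionise under a catalytic, weakly silyl-cleaving Lewis acid (Sc(OTf)3, CH2Cl2, −20 °C) in the presence of Et3SiH, with no silyl triflate and no free hemiketal hydroxyl present. It returns to the route at 20 after the same separation.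

3. Step 4 (epoxide opening). The amide may abstract a proton from the ring CH2 at C5 instead of the methyl group, giving the endocyclic alkene, or the epoxy silyl ether may undergo Lewis-acid rearrangement. The fallback replaces the external base by hydroxyl-directed delivery. It sets out from the free epoxy alcohol 3, which is treated with Ti(OiPr)4 (stoichiometric, CH2Cl2, rt). The titanium alkoxide of the primary hydroxyl activates the epoxide internally, the distal C6–O bond breaks and a ligand alkoxide removes a proton from the methyl group cis to the CH2O arm, giving (1S)-1-(hydroxymethyl)-2,2-dimethyl-6-methylidenecyclohexan-1-ol F5. Bis-silylation of both hydroxyls (Et3SiOTf in excess, 2,6-lutidine) returns to the route at 6.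

**Further compounds**

F1 | step 11 | 2-{2-[(1S)-2,2-dimethyl-6-methylidene-1-(triethylsilyloxy)cyclohexyl]ethyl}-2-methylcyclobutan-1-ol | C=C1CCCC(C)(C)[C@@]1(O[Si](CC)(CC)CC)CCC1(C)CCC1O
F2 | step 11 | 6-{2-[(1S)-2,2-dimethyl-6-methylidene-1-(triethylsilyloxy)cyclohexyl]ethyl}-6-methyl-1,2-dioxan-3-ol | C=C1CCCC(C)(C)[C@@]1(O[Si](CC)(CC)CC)CCC1(C)CCC(O)OO1
F3 | step 11 | 6-{2-[(1S)-2,2-dimethyl-6-methylidene-1-(triethylsilyloxy)cyclohexyl]ethyl}-6-methyl-1,2-dioxan-3-yl acetate | C=C1CCCC(C)(C)[C@@]1(O[Si](CC)(CC)CC)CCC1(C)CCC(OC(C)=O)OO1
F4 | step 12 | methyl 2-[3-acetoxy-6-methyl-6-{2-[(1S)-2,2-dimethyl-6-methylidene-1-(triethylsilyloxy)cyclohexyl]ethyl}-1,2-dioxan-3-yl]propanoate | C=C1CCCC(C)(C)[C@@]1(O[Si](CC)(CC)CC)CC[C@@]1(C)CCC(OC(C)=O)(C(C)C(=O)OC)OO1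
F5 | step 4 | (1S)-1-(hydroxymethyl)-2,2-dimethyl-6-methylidenecyclohexan-1-ol | C=C1CCCC(C)(C)[C@@]1(O)CO
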